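The trap in these runs was the percentage column. At 60.0 s ring read 29.0% in oak and 22.3% in ash, lower at the larger charge. But what was asked is a concentration, and percent times charge gave 0.0180 M in oak against 0.0468 M in ash, which is more.

| flask | starting material | remark | time |
|---|---|---|---|
| oak | 0.062 M | run made earlier |  |
| elm | 0.095 M | run made earlier |  |
| ash | 0.21 M | run made earlier |  |
| teal | 0.050 M |  | 2.0 min |
| green | 0.10 M |  | 2.0 min |
| ochre | 0.20 M |  | 2.0 min |

| oak: time / s | oak: ring / % | elm: time / s | elm: ring / % | ash: time / s | ash: ring / % |
|---|---|---|---|---|---|
| 10.0 | 40.3 | 10.0 | 35.4 | 12.0 | 25.8 |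
| 15.0 | 36.6 | 15.0 | 32.8 | 25.0 | 24.2 |
| 30.0 | 31.0 | 30.0 | 29.0 | 40.0 | 23.1 |
| 40.0 | 29.8 | 40.0 | 27.4 | 50.0 | 22.2 |
| 60.0 | 29.0 | 60.0 | 26.7 | 60.0 | 22.3 |

(standard deviation of a reading: 0.5 percentage points)

- "hardly changes" means that all values lie within two and a half points (for a concentration: within two and a half percent of the largest)

1. [ring] at the end for teal, green, ochre, in this order
2. the course of these numbers from the first flask to the last (falls, then rises / rises all the way / falls all the way / hardly changes / rises, then falls)

So I went to logarithms. In powers of ten, ash held 0.415 more ring on 0.530 more charge. That gave 0.785 for the plateau order, the logarithm of the ratio of ring concentrations divided by the logarithm of the ratio of charges.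

For a second way I took different readings of the same two flasks, those at 40.0 s, and got 0.791. The earlier readings could have cheated if ring were still relaxing, and I could not call that over: oak fell 0.8 percentage points from there to 60.0 s, against a scatter of 0.5 points. But the order rests on the ratio between the two flasks, and ash fell 0.8 points over the same stretch. The two ways agreed, so I trusted the order.

The asked 2.0 min is twice the last reading, and I assumed ring would lose little beyond that reading. Scaling from oak by the order, I reckoned 0.0152 M for teal, 0.0262 M for green and 0.0451 M for ochre, a row that rose.

The forecast, made from the same runs, gave 0.015 M, 0.026 M and 0.045 M, course rises all the way, on the ground that “absolute [ring] still climbs”. My numbers rounded to the same values.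

The flasks gave 0.0135 M, 0.0249 M and 0.0439 M, course rises all the way, so the forecast held.

    starting material ⇌ ring (K = 2.70, k = 0.449 /s)
    2 starting material ⇌ open dimer (K = 100 /M, k = 3.61 /M/s)
    ring ⇌ isomer of the product (K = 2.06, k = 0.0340 /s)

In teal the relaxation half-life of ring and isomer of the product, 0.229 min, is short against the asked 2.0 min, and teal's ring stood at 27.0% after 2.00 min and 26.4% after 20.0 min. Carried by the plateau order 0.785 from green's 0.0249 M to the charge of ochre, ring came to 0.0429 M, and ochre held 0.0439 M.

The earlier runs and the new flask are simulated with made-up constants, noise included.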